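**Strategy.** The route rests on cutting the C4a–C5 bond of ring A. Ring A is a phloroglucinol whose C4a bears the C4 ketone while C5, C7 and C8a carry oxygen, the 1,3,5-pattern of a folded polyketide. The precursor is therefore a (2S)-2-aryl-2,3-dihydropyran-4-one (the finished ring C with its stereocentre) carrying a CH2C(=O)CH2CO2Me chain on C6, released from a dioxinone only after the pyranone exists. In one operation a magnesium-mediated Claisen closure joins pyranone C5 to the ester carbon and enolisation aromatises ring A, giving the 5,7-dihydroxyflavanone without any phenol protection. Two deprotections follow.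

Key step: step 12

Remarks on the chemistry:
- Numbering: flavanone numbering is used for ring A and ring C (O1, C2, C3, C4, C4a, C5 to C8, C8a); the side chain is C7 (benzylic carbinol), C8 (aryloxy carbon), C9 (CH2OH). The target is 2S,7R,8R (threo).
- Abbreviation in names: Ar = 4-{[(4R,5R)-4-(4-benzyloxyphenyl)-2,2-dimethyl-1,3-dioxan-5-yl]oxy}-3,5-dimethoxyphenyl, that is ring B with the acetonide-protected side chain.
- Assumption: the chloroacetyl imide used in step 1 is purchased; otherwise it is one N-acylation of (S)-4-benzyl-1,3-oxazolidin-2-one.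
- Design remark: a free 3,5,7-triketo ester would aromatise by aldol closure, so the acetoacetate terminus is carried as a dioxinone until the δ-hydroxy-β-diketone has closed to the pyranone.

**Route**

Step 1
Reactants: 1 methyl 4-hydroxy-3,5-dimethoxybenzoate (methyl syringate); 2 (4S)-4-benzyl-3-(chloroacetyl)-1,3-oxazolidin-2-one
Product: 3 methyl 4-{2-[(4S)-4-benzyl-2-oxo-1,3-oxazolidin-3-yl]-2-oxoethoxy}-3,5-dimethoxybenzoate
Conditions: K2CO3, KI (cat.), acetone, 55 °C
Reagents that add atoms: none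
Why: Williamson ether synthesis: the phenoxide of 1 displaces the halide of the very SN2-reactive α-halo imide faster than it can attack the imide carbonyl, and no stereocentre is involved.

Step 2
Reactants: 3 aryloxyacetyl imide; 4 4-benzyloxybenzaldehyde
Product: 6 methyl 4-{[(2S,3R)-1-[(4S)-4-benzyl-2-oxo-1,3-oxazolidin-3-yl]-3-(4-benzyloxyphenyl)-3-hydroxy-1-oxopropan-2-yl]oxy}-3,5-dimethoxybenzoate, via boron enolate 5 (not isolated)
Conditions: Bu2BOTf, Et3N, CH2Cl2, −78 to 0 °C; then 4, −78 to 0 °C; pH 7 buffer, MeOH, 30% H2O2, 0 °C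
Reagents that add atoms: none
Why: Evans syn aldol reaction: soft enolisation gives the Z-boron enolate 5, which adds to the aldehyde through a chair Zimmerman–Traxler transition state on the face opposite the benzyl group of the (S)-auxiliary, so that the aryloxy carbon (2S in 6, later C8 R) and the carbinol carbon (3R, later C7 R) are set together as the syn (threo) pair.

Step 3
Reactants: 6 syn aldol adduct
Product: 7 methyl 4-{[(1R,2R)-1-(4-benzyloxyphenyl)-1,3-dihydroxypropan-2-yl]oxy}-3,5-dimethoxybenzoate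
Conditions: NaBH4, THF/H2O (4:1), 0 °C to rt
Reagents that add atoms: none
Why: Reductive cleavage of the N-acyloxazolidinone by borohydride gives the primary alcohol and returns the auxiliary, while the electron-rich methyl benzoate is not reduced under these aqueous conditions and neither stereocentre is touched.

Step 4
Reactants: 7 diol
Product: 8 methyl 4-{[(4R,5R)-4-(4-benzyloxyphenyl)-2,2-dimethyl-1,3-dioxan-5-yl]oxy}-3,5-dimethoxybenzoate (Ar–CO2Me)
Conditions: 2,2-dimethoxypropane, PPTS (cat.), acetone, rt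
Reagents that add atoms: 2,2-dimethoxypropane, COC(C)(C)OC
Why: Acid-catalysed transacetalisation (acetonide formation) closes a 1,3-dioxane on the 1,3-diol; PPTS is too weak to ionise the benzylic C–O bond, so both stereocentres are retained.

Step 5
Reactants: 8 aryl ester Ar–CO2Me; 9 N-methoxy-N-methylacetamide
Product: 11 3-Ar-N-methoxy-N-methyl-3-oxopropanamide, via lithium enolate 10 (not isolated)
Conditions: LiN(iPr)2, THF, −78 °C (9 and base 3 equiv each); then 8, −78 to −40 °C; aq. NH4Cl
Reagents that add atoms: none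
Why: Crossed Claisen condensation: the strongly nucleophilic amide enolate 10 is acylated at low temperature by the non-enolisable aryl ester, and deprotonation of the β-keto amide formed drives the reaction and prevents a second addition.

Step 6
Reactants: 11 β-keto Weinreb amide
Product: 12 (3S)-3-Ar-3-hydroxy-N-methoxy-N-methylpropanamide
Conditions: RuCl[(S,S)-TsDPEN](p-cymene) (2 mol%), HCO2H/Et3N (amine in slight excess), DMF, 30 °C
Reagents that add atoms: none
Why: Noyori–Ikariya asymmetric transfer hydrogenation: the (S,S)-ligated ruthenium hydride reduces the aryl ketone through the six-membered outer-sphere transition state in which a CH–π contact orients the aryl group, the mode that gives (S)-1-arylalkanols, and this sets the future C2 as S.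

Step 7
Reactants: 12 (S)-β-hydroxy Weinreb amide
Product: 13 (3S)-3-Ar-N-methoxy-N-methyl-3-(triethylsilyloxy)propanamide
Conditions: Et3SiCl, imidazole, DMF, 0 °C to rt
Reagents that add atoms: chlorotriethylsilane, CC[Si](Cl)(CC)CC
Why: Silylation of the secondary alcohol under imidazole catalysis; the triethylsilyl ether prevents alkoxide formation and retro-aldol cleavage in the strongly basic step 9 and can later be removed without acid strong enough to harm the acetonide.

Step 8
Reactants: 14 2,2,6-trimethyl-4H-1,3-dioxin-4-one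
Product: 16 2,2-dimethyl-6-(2-oxopropyl)-4H-1,3-dioxin-4-one, via lithium dienolate 15 (not isolated)
Conditions: LiN(SiMe3)2, THF, −78 °C (14 and base 2 equiv each); then AcCl (1 equiv), −78 °C
Reagents that add atoms: acetyl chloride, CC(Cl)=O
Why: Claisen-type γ-acylation of the lithium dienolate 15 by an acid chloride; the second equivalent of dienolate absorbs the acidic proton of the product, which protects it from further acylation.

Step 9
Reactants: 13 silyl-protected Weinreb amide; 16 keto-dioxinone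
Product: 18 6-[(6S)-6-Ar-2,4-dioxo-6-(triethylsilyloxy)hexyl]-2,2-dimethyl-4H-1,3-dioxin-4-one, via dilithium dianion 17 (not isolated)
Conditions: 16 (2.5 equiv), LiN(iPr)2 (5 equiv), THF, −78 to −40 °C; then 13, −78 to −30 °C; cold aq. NH4Cl
Reagents that add atoms: none
Why: Claisen-type acylation of a 1,3-dicarbonyl dianion: the terminal, more reactive carbanion of 17 adds to the Weinreb amide, whose chelated tetrahedral adduct survives until work-up and so prevents over-addition, and the silyloxy stereocentre is not involved.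

Step 10
Reactants: 18 diketo-dioxinone
Product: 20 6-{[(2S)-2-Ar-4-oxo-3,4-dihydro-2H-pyran-6-yl]methyl}-2,2-dimethyl-4H-1,3-dioxin-4-one, via hydroxy diketone 19 (not isolated)
Conditions: HF·pyridine, pyridine, THF, 0 °C to rt; then PPTS (cat.), 4 Å molecular sieves, CH2Cl2, rt
Reagents that add atoms: none
Why: Fluoride removes the silyl group, the freed δ-hydroxyl adds to the remote ketone to give a six-membered hemiketal, and acid-catalysed dehydration (cyclodehydration of a δ-hydroxy-β-diketone) gives the conjugated 2,3-dihydropyran-4-one; the C–O bond at the stereocentre is never broken, so C2 stays S, and buffered fluoride followed by anhydrous PPTS spares the acetonide and the dioxinone.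

Step 11
Reactants: 20 pyranone-dioxinone
Product: 22 methyl 4-[(2S)-2-Ar-4-oxo-3,4-dihydro-2H-pyran-6-yl]-3-oxobutanoate, via acylketene 21 (not isolated)
Conditions: MeOH (20 equiv), toluene, 110 °C, sealed tube
Reagents that add atoms: methanol, CO
Why: Thermal retro-hetero-Diels–Alder fragmentation of the dioxinone expels acetone and gives acylketene 21, which excess methanol captures as the β-keto ester (standard dioxinone alcoholysis) under neutral conditions that leave C2 and the acetonide untouched.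

Step 12
Reactants: 22 pyranone β-keto ester
Product: 24 (2S)-2-Ar-5,7-dihydroxy-2,3-dihydro-4H-chromen-4-one, via triketone tautomer 23 (not isolated)
Conditions: Mg(OMe)2 (4 equiv), MeOH/THF, 0 °C to rt; cold dilute HCl to pH 4
Reagents that add atoms: none
Why: Proposed new method: Mg(OMe)2 should convert 22 into a chelated magnesium polyenolate; removal of a proton from the methylene between pyranone C6 and the chain ketone makes pyranone C5 nucleophilic through the vinylogous ester, C5 adds to the ester carbonyl, methoxide leaves and triketone 23 enolises irreversibly to the aromatic ring A. The closest known reaction type is the Claisen (Dieckmann-type) cyclisation of open-chain 3,5,7-triketo esters to acylphloroglucinols under Mg(OMe)2; the new element is that two of the chain carbonyls are tied up in a dihydropyranone that already carries ring C. Ring A closes in a 6-(enolexo)-exo-trig acyl substitution that forms only the C4a–C5 bond. No stereocentre is created; C2 is a spectator, and it should survive because the chain methylenes are far more acidic than C3–H, so the C3 enolate needed for retro-oxa-Michael opening is not formed, and the reaction is stopped cold as soon as 22 is consumed. The selectivity needed is C-acylation at pyranone C5 over aldol attack of the ester α-carbon on C4; it is secured because C4 is a weakly electrophilic vinylogous ester carbonyl that turns into an enolate carbon once the dienolate forms, whereas the Claisen path is pulled forward by aromatisation.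

Step 13
Reactants: 24 acetonide-protected flavanone
Product: 25 (2S)-2-(4-{[(1R,2R)-1-(4-benzyloxyphenyl)-1,3-dihydroxypropan-2-yl]oxy}-3,5-dimethoxyphenyl)-5,7-dihydroxy-2,3-dihydro-4H-chromen-4-one
Conditions: AcOH/THF/H2O (3:1:1), 35 °C
Reagents that add atoms: none
Why: Acid-catalysed hydrolysis of the isopropylidene acetal; dilute acetic acid should not ionise the benzylic C7–O bond while the para oxygen is still benzylated, and flavanones are configurationally stable to weak acid, so all three stereocentres should be retained.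

Step 14
Reactants: 25 benzyl-protected flavanone diol
Product: 26 (2S)-2-(4-{[(1R,2R)-1,3-dihydroxy-1-(4-hydroxyphenyl)propan-2-yl]oxy}-3,5-dimethoxyphenyl)-5,7-dihydroxy-2,3-dihydro-4H-chromen-4-one (target)
Conditions: H2 (1 atm), 10% Pd/C, EtOAc, rt
Reagents that add atoms: none
Why: Catalytic hydrogenolysis of the benzyl aryl ether, which under neutral conditions at one atmosphere is much faster than reduction of the hydrogen-bonded aryl ketone or cleavage of the benzylic C7–OH and C2–O1 bonds.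

**Compound list**

1 | methyl 4-hydroxy-3,5-dimethoxybenzoate (methyl syringate) | COC(=O)c1cc(OC)c(O)c(OC)c1 | starting material
2 | (4S)-4-benzyl-3-(chloroacetyl)-1,3-oxazolidin-2-one | ClCC(=O)N1C(=O)OC[C@@H]1Cc1ccccc1 | starting material
3 | methyl 4-{2-[(4S)-4-benzyl-2-oxo-1,3-oxazolidin-3-yl]-2-oxoethoxy}-3,5-dimethoxybenzoate | COC(=O)c1cc(OC)c(OCC(=O)N2C(=O)OC[C@@H]2Cc2ccccc2)c(OC)c1 | intermediate
4 | 4-benzyloxybenzaldehyde | O=Cc1ccc(OCc2ccccc2)cc1 | starting material
5 | (Z)-dibutylboron enolate of 3 | CCCCB(CCCC)O/C(N1C(=O)OC[C@@H]1Cc1ccccc1)=C\Oc1c(OC)cc(C(=O)OC)cc1OC | intermediate (not isolated)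
6 | methyl 4-{[(2S,3R)-1-[(4S)-4-benzyl-2-oxo-1,3-oxazolidin-3-yl]-3-(4-benzyloxyphenyl)-3-hydroxy-1-oxopropan-2-yl]oxy}-3,5-dimethoxybenzoate | COC(=O)c1cc(OC)c(O[C@H](C(=O)N2C(=O)OC[C@@H]2Cc2ccccc2)[C@H](O)c2ccc(OCc3ccccc3)cc2)c(OC)c1 | intermediate
7 | methyl 4-{[(1R,2R)-1-(4-benzyloxyphenyl)-1,3-dihydroxypropan-2-yl]oxy}-3,5-dimethoxybenzoate | COC(=O)c1cc(OC)c(O[C@H](CO)[C@H](O)c2ccc(OCc3ccccc3)cc2)c(OC)c1 | intermediate
8 | methyl 4-{[(4R,5R)-4-(4-benzyloxyphenyl)-2,2-dimethyl-1,3-dioxan-5-yl]oxy}-3,5-dimethoxybenzoate (Ar–CO2Me) | COC(=O)c1cc(OC)c(O[C@@H]2COC(C)(C)O[C@@H]2c2ccc(OCc3ccccc3)cc2)c(OC)c1 | intermediate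
9 | N-methoxy-N-methylacetamide | CC(=O)N(C)OC | starting material
10 | lithium enolate of 9 | C=C(O[Li])N(C)OC | intermediate (not isolated)
11 | 3-Ar-N-methoxy-N-methyl-3-oxopropanamide | CON(C)C(=O)CC(=O)c1cc(OC)c(O[C@@H]2COC(C)(C)O[C@@H]2c2ccc(OCc3ccccc3)cc2)c(OC)c1 | intermediate
12 | (3S)-3-Ar-3-hydroxy-N-methoxy-N-methylpropanamide | CON(C)C(=O)C[C@H](O)c1cc(OC)c(O[C@@H]2COC(C)(C)O[C@@H]2c2ccc(OCc3ccccc3)cc2)c(OC)c1 | intermediate
13 | (3S)-3-Ar-N-methoxy-N-methyl-3-(triethylsilyloxy)propanamide | CC[Si](CC)(CC)O[C@@H](CC(=O)N(C)OC)c1cc(OC)c(O[C@@H]2COC(C)(C)O[C@@H]2c2ccc(OCc3ccccc3)cc2)c(OC)c1 | intermediate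
14 | 2,2,6-trimethyl-4H-1,3-dioxin-4-one | CC1=CC(=O)OC(C)(C)O1 | starting material
15 | lithium dienolate of 14 | C=C1C=C(O[Li])OC(C)(C)O1 | intermediate (not isolated)
16 | 2,2-dimethyl-6-(2-oxopropyl)-4H-1,3-dioxin-4-one | CC(=O)CC1=CC(=O)OC(C)(C)O1 | intermediate
17 | dilithium dianion (bis-enolate) of 16 | C=C(O[Li])C=C1C=C(O[Li])OC(C)(C)O1 | intermediate (not isolated)
18 | 6-[(6S)-6-Ar-2,4-dioxo-6-(triethylsilyloxy)hexyl]-2,2-dimethyl-4H-1,3-dioxin-4-one | CC[Si](CC)(CC)O[C@@H](CC(=O)CC(=O)CC1=CC(=O)OC(C)(C)O1)c1cc(OC)c(O[C@@H]2COC(C)(C)O[C@@H]2c2ccc(OCc3ccccc3)cc2)c(OC)c1 | intermediate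
19 | 6-[(6S)-6-Ar-6-hydroxy-2,4-dioxohexyl]-2,2-dimethyl-4H-1,3-dioxin-4-one (open form, in equilibrium with its cyclic hemiketal) | O[C@@H](CC(=O)CC(=O)CC1=CC(=O)OC(C)(C)O1)c1cc(OC)c(O[C@@H]2COC(C)(C)O[C@@H]2c2ccc(OCc3ccccc3)cc2)c(OC)c1 | intermediate (not isolated)
20 | 6-{[(2S)-2-Ar-4-oxo-3,4-dihydro-2H-pyran-6-yl]methyl}-2,2-dimethyl-4H-1,3-dioxin-4-one | O=C1C=C(CC2=CC(=O)C[C@H](O2)c2cc(OC)c(O[C@@H]3COC(C)(C)O[C@@H]3c3ccc(OCc4ccccc4)cc3)c(OC)c2)OC(C)(C)O1 | intermediate
21 | acylketene, 4-[(2S)-2-Ar-4-oxo-3,4-dihydro-2H-pyran-6-yl]-3-oxobut-1-en-1-one | O=C=CC(=O)CC1=CC(=O)C[C@H](O1)c1cc(OC)c(O[C@@H]2COC(C)(C)O[C@@H]2c2ccc(OCc3ccccc3)cc2)c(OC)c1 | intermediate (not isolated)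
22 | methyl 4-[(2S)-2-Ar-4-oxo-3,4-dihydro-2H-pyran-6-yl]-3-oxobutanoate | COC(=O)CC(=O)CC1=CC(=O)C[C@H](O1)c1cc(OC)c(O[C@@H]2COC(C)(C)O[C@@H]2c2ccc(OCc3ccccc3)cc2)c(OC)c1 | intermediate
23 | (2S)-2-Ar-2,3-dihydro-4H-chromene-4,5,7(4aH,6H)-trione (non-aromatic Claisen adduct, C4a undefined) | O=C1CC(=O)C=C2O[C@H](c3cc(OC)c(O[C@@H]4COC(C)(C)O[C@@H]4c4ccc(OCc5ccccc5)cc4)c(OC)c3)CC(=O)C12 | intermediate (not isolated)
24 | (2S)-2-Ar-5,7-dihydroxy-2,3-dihydro-4H-chromen-4-one | COc1cc([C@@H]2CC(=O)c3c(O)cc(O)cc3O2)cc(OC)c1O[C@@H]1COC(C)(C)O[C@@H]1c1ccc(OCc2ccccc2)cc1 | intermediate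
25 | (2S)-2-(4-{[(1R,2R)-1-(4-benzyloxyphenyl)-1,3-dihydroxypropan-2-yl]oxy}-3,5-dimethoxyphenyl)-5,7-dihydroxy-2,3-dihydro-4H-chromen-4-one | COc1cc([C@@H]2CC(=O)c3c(O)cc(O)cc3O2)cc(OC)c1O[C@H](CO)[C@H](O)c1ccc(OCc2ccccc2)cc1 | intermediate
26 | (2S)-2-(4-{[(1R,2R)-1,3-dihydroxy-1-(4-hydroxyphenyl)propan-2-yl]oxy}-3,5-dimethoxyphenyl)-5,7-dihydroxy-2,3-dihydro-4H-chromen-4-one | COc1cc([C@@H]2CC(=O)c3c(O)cc(O)cc3O2)cc(OC)c1O[C@H](CO)[C@H](O)c1ccc(O)cc1 | target

**Step count**

Total: 14 steps. Longest linear sequence: 13 steps (steps 1 to 7 and 9 to 14, from methyl syringate); step 8 is a one-step side branch.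

**Steps most likely to fail**

Step 12 (proposed new method). Two processes may defeat it: aldol closure of the ester α-carbon onto C4 in place of C-acylation at C5, and base-mediated opening of the flavanone product to the chalcone, which would erode the configuration at C2. The fallback uses known chemistry only: ring A is taken ready-made as a chromone and C2 is created by rhodium-catalysed asymmetric 1,4-addition of an arylboronic acid (Hayashi–Miyaura type). It sets out from 2 and 4 and comes back to the route at 26.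
- Commercial 4-bromo-2,6-dimethoxyphenol is alkylated with 2 as in step 1 to give (4S)-4-benzyl-3-[(4-bromo-2,6-dimethoxyphenoxy)acetyl]-1,3-oxazolidin-2-one F1.
- The aldol with 4 as in step 2 gives the syn adduct (4S)-4-benzyl-3-[(2S,3R)-3-(4-benzyloxyphenyl)-2-(4-bromo-2,6-dimethoxyphenoxy)-3-hydroxypropanoyl]-1,3-oxazolidin-2-one F2.
- NaBH4 in THF/H2O gives (1R,2R)-1-(4-benzyloxyphenyl)-2-(4-bromo-2,6-dimethoxyphenoxy)propane-1,3-diol F3.
- 2,2-Dimethoxypropane and PPTS give (4R,5R)-4-(4-benzyloxyphenyl)-5-(4-bromo-2,6-dimethoxyphenoxy)-2,2-dimethyl-1,3-dioxane F4.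
- Bromine–lithium exchange (n-BuLi, THF, −78 °C), B(OiPr)3 and aqueous NH4Cl give the arylboronic acid Ar–B(OH)2 F5.
- Commercial 5,7-dihydroxy-4H-chromen-4-one is benzylated (BnBr, K2CO3, DMF) to 5,7-bis(benzyloxy)-4H-chromen-4-one F6.
- [RhCl(C2H4)2]2 with a chiral bicyclic diene ligand (the enantiomer that delivers 2S), catalytic KOH, dioxane/H2O should join F5 and F6 to (2S)-2-Ar-5,7-bis(benzyloxy)-2,3-dihydro-4H-chromen-4-one F7.
- AcOH/THF/H2O as in step 13 gives the diol (2S)-5,7-bis(benzyloxy)-2-(4-{[(1R,2R)-1-(4-benzyloxyphenyl)-1,3-dihydroxypropan-2-yl]oxy}-3,5-dimethoxyphenyl)-2,3-dihydro-4H-chromen-4-one F8, and hydrogenolysis of the three benzyl ethers as in step 14 gives 26.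

Step 9. The dianion may act as a base toward the Weinreb amide, with loss of the silyloxy group by elimination, or acylation may stall, and the enolised product may begin to aromatise by aldol closure during work-up. The fallback replaces acylation by aldol addition and oxidation; it sets out from 13 and comes back at 18. Reduction of 13 with iBu2AlH (THF, −78 °C) gives (3S)-3-Ar-3-(triethylsilyloxy)propanal F9. Addition of dianion 17 at −78 °C gives 6-[(6S)-6-Ar-4-hydroxy-2-oxo-6-(triethylsilyloxy)hexyl]-2,2-dimethyl-4H-1,3-dioxin-4-one F10 as a mixture of carbinol epimers. Dess–Martin periodinane with NaHCO3 in CH2Cl2 oxidises both epimers to 18.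

Step 10. Desilylation may be accompanied by partial loss of the acetonide, or the enolised diketone may close onto the dioxinone ring by aldol aromatisation before the hemiketal forms. The fallback omits the silyl ether; it sets out from 12 and comes back at 20. Alcohol 12 is added to an extra equivalent of dianion 17 (3.5 equiv in all, THF, −78 to −30 °C), so that its lithium alkoxide is the species acylated. Mildly acidic quench then delivers 19 directly as its hemiketal, which masks the diketone at once, and PPTS with 4 Å molecular sieves in CH2Cl2 dehydrates it to 20. This fallback makes no compound outside the list (entry F0).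

**Further compounds**

F1 | step 12 | (4S)-4-benzyl-3-[(4-bromo-2,6-dimethoxyphenoxy)acetyl]-1,3-oxazolidin-2-one | COc1cc(Br)cc(OC)c1OCC(=O)N1C(=O)OC[C@@H]1Cc1ccccc1
F2 | step 12 | (4S)-4-benzyl-3-[(2S,3R)-3-(4-benzyloxyphenyl)-2-(4-bromo-2,6-dimethoxyphenoxy)-3-hydroxypropanoyl]-1,3-oxazolidin-2-one | COc1cc(Br)cc(OC)c1O[C@H](C(=O)N1C(=O)OC[C@@H]1Cc1ccccc1)[C@H](O)c1ccc(OCc2ccccc2)cc1
F3 | step 12 | (1R,2R)-1-(4-benzyloxyphenyl)-2-(4-bromo-2,6-dimethoxyphenoxy)propane-1,3-diol | COc1cc(Br)cc(OC)c1O[C@H](CO)[C@H](O)c1ccc(OCc2ccccc2)cc1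
F4 | step 12 | (4R,5R)-4-(4-benzyloxyphenyl)-5-(4-bromo-2,6-dimethoxyphenoxy)-2,2-dimethyl-1,3-dioxane | COc1cc(Br)cc(OC)c1O[C@@H]1COC(C)(C)O[C@@H]1c1ccc(OCc2ccccc2)cc1
F5 | step 12 | arylboronic acid Ar–B(OH)2 | COc1cc(B(O)O)cc(OC)c1O[C@@H]1COC(C)(C)O[C@@H]1c1ccc(OCc2ccccc2)cc1
F6 | step 12 | 5,7-bis(benzyloxy)-4H-chromen-4-one | O=c1ccoc2cc(OCc3ccccc3)cc(OCc3ccccc3)c12
F7 | step 12 | (2S)-2-Ar-5,7-bis(benzyloxy)-2,3-dihydro-4H-chromen-4-one | COc1cc([C@@H]2CC(=O)c3c(OCc4ccccc4)cc(OCc4ccccc4)cc3O2)cc(OC)c1O[C@@H]1COC(C)(C)O[C@@H]1c1ccc(OCc2ccccc2)cc1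
F8 | step 12 | (2S)-5,7-bis(benzyloxy)-2-(4-{[(1R,2R)-1-(4-benzyloxyphenyl)-1,3-dihydroxypropan-2-yl]oxy}-3,5-dimethoxyphenyl)-2,3-dihydro-4H-chromen-4-one | COc1cc([C@@H]2CC(=O)c3c(OCc4ccccc4)cc(OCc4ccccc4)cc3O2)cc(OC)c1O[C@H](CO)[C@H](O)c1ccc(OCc2ccccc2)cc1
F9 | step 9 | (3S)-3-Ar-3-(triethylsilyloxy)propanal | CC[Si](CC)(CC)O[C@@H](CC=O)c1cc(OC)c(O[C@@H]2COC(C)(C)O[C@@H]2c2ccc(OCc3ccccc3)cc2)c(OC)c1
F10 | step 9 | 6-[(6S)-6-Ar-4-hydroxy-2-oxo-6-(triethylsilyloxy)hexyl]-2,2-dimethyl-4H-1,3-dioxin-4-one (both C4 epimers) | CC[Si](CC)(CC)O[C@@H](CC(O)CC(=O)CC1=CC(=O)OC(C)(C)O1)c1cc(OC)c(O[C@@H]2COC(C)(C)O[C@@H]2c2ccc(OCc3ccccc3)cc2)c(OC)c1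
F0 | step 10 | none | none
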